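**Assumption (one line):** 4-methylpent-2-yn-1-ol and 2,4-dibromobut-1-ene are taken as catalogue chemicals; atom labels follow cembrane numbering (C1 = iPr-bearing carbon, C4 = CO2Me-bearing carbon, C7 = CH(OAc), C8 = C(Me)–O, C12 = lactone α-carbon, C20 = lactone C=O).

## Retrosynthetic overview

1. Last ring (14-membered carbocycle): the C5–C6 bond, by 14-endo cyclisation of a C6 primary alkyl radical onto a Morita–Baylis–Hillman (MBH) acetate; loss of acetate in the same step creates C3=C4 and completes the dienoate.
2. MBH acetate from the C3 enal and methyl propiolate; the radical precursor (C6–I) from the primary alcohol of an epoxy-alcohol-derived diol.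
3. First ring (ε-lactone): ring-closing metathesis of a tertiary 2-substituted acrylate, which forces the cis C11=C12 geometry.
4. That tertiary ester and both stereocentres: Ti-mediated opening at C8 (inversion) of a Sharpless epoxy alcohol by the "east" acrylic acid.
5. Fragments: epoxy alcohol from hex-1-en-5-yne (carboalumination, asymmetric epoxidation); acid from 4-methylpent-2-yn-1-ol, 2,4-dibromobut-1-ene and CO.

## Route

**Step 1**
Reactants: 1, hex-1-en-5-yne
Product: 2, (2E)-3-methylhepta-2,6-dien-1-ol
Conditions: Me3Al (2 equiv), Cp2ZrCl2 (20 mol%), CH2Cl2, 0 °C → rt; then n-BuLi, THF, −78 °C; (CH2O)n, → rt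
Reagents that add atoms: trimethylaluminium, C[Al](C)C; paraformaldehyde (as formaldehyde), C=O
Why: Negishi Zr-catalysed syn-carboalumination of the terminal alkyne (much faster than the terminal alkene) and trapping of the alkenyl alanate with formaldehyde gives the E-trisubstituted allylic alcohol, as in the geraniol synthesis.

**Step 2**
Reactants: 2, (2E)-3-methylhepta-2,6-dien-1-ol
Product: 3, [(2R,3R)-3-(but-3-en-1-yl)-3-methyloxiran-2-yl]methanol
Conditions: Ti(OiPr)4 (10 mol%), D-(−)-diethyl tartrate (12 mol%), t-BuOOH, 4 Å MS, CH2Cl2, −20 °C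
Reagents that add atoms: tert-butyl hydroperoxide, CC(C)(C)OO
Why: Sharpless asymmetric epoxidation acts only on the allylic alkene, and D-(−)-DET gives the (2R,3R)-epoxide (the enantiomer of the L-DET/geraniol case), fixing C7 and setting up C8.

**Step 3**
Reactants: 4, 4-methylpent-2-yn-1-ol
Product: 5, (2Z)-3-iodo-4-methylpent-2-en-1-ol
Conditions: Red-Al, THF, 0 °C → rt; EtOAc; then I2, −78 °C
Reagents that add atoms: iodine, II
Why: Hydroxyl-directed trans-hydroalumination places Al on C3 cis to CH2OH, and iodinolysis with retention gives the Z-vinyl iodide that fixes the later C1=C2 geometry.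

**Step 4**
Reactants: 5, (2Z)-3-iodo-4-methylpent-2-en-1-ol; 6, 2,4-dibromobut-1-ene
Product: 7, (2E)-6-bromo-3-(propan-2-yl)hepta-2,6-dien-1-ol
Conditions: 6, Zn dust, LiCl, THF, 40 °C (alkylzinc bromide, 2.5 equiv); then 5, Pd(OAc)2/SPhos (2/4 mol%), THF, rt
Reagents that add atoms: none
Why: Negishi sp3–sp2 coupling with retention puts the new chain cis to CH2OH; Zn inserts only into the alkyl C–Br and Pd reacts with the vinyl iodide in preference to the 2-bromoalkene.

**Step 5**
Reactants: 7, (2E)-6-bromo-3-(propan-2-yl)hepta-2,6-dien-1-ol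
Product: 8, (5E)-7-hydroxy-2-methylidene-5-(propan-2-yl)hept-5-enoic acid
Conditions: Pd(OAc)2 (5 mol%), Xantphos, CO (1 atm), H2O, Et3N, DMF, 70 °C
Reagents that add atoms: carbon monoxide, [C-]#[O+]; water, O
Why: Pd-catalysed hydroxycarbonylation of the 2-bromo-1-alkene gives the 2-substituted acrylic acid directly.

**Step 6**
Reactants: 3, [(2R,3R)-3-(but-3-en-1-yl)-3-methyloxiran-2-yl]methanol; 8, (5E)-7-hydroxy-2-methylidene-5-(propan-2-yl)hept-5-enoic acid
Product: 9, (2R,3S)-1,2-dihydroxy-3-methylhept-6-en-3-yl (5E)-7-hydroxy-2-methylidene-5-(propan-2-yl)hept-5-enoate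
Conditions: Ti(OiPr)4 (1.5 equiv), CH2Cl2, 0 °C → rt; tartaric acid work-up; used at once
Reagents that add atoms: none
Why: Sharpless–Caron Ti(OiPr)4-mediated opening of a 2,3-epoxy alcohol delivers the titanium-bound carboxylate to C3 (here also the tertiary, electronically favoured carbon) with inversion, so C8 becomes S with the acyl oxygen on it while C7 keeps the epoxide oxygen (R).

**Step 7**
Reactants: 9, the tertiary acrylate triol
Product: 10, (7S)-7-[(1R)-1,2-dihydroxyethyl]-3-[(3E)-5-hydroxy-3-(propan-2-yl)pent-3-en-1-yl]-7-methyl-6,7-dihydrooxepin-2(5H)-one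
Conditions: Hoveyda–Grubbs II (10 mol%), 1,4-benzoquinone (10 mol%), toluene (2 mM), 80 °C
Reagents that add atoms: none
Why: Ring-closing metathesis between the terminal vinyl group and the acrylate methylene (ethylene lost) closes the seven-membered lactone, so C11=C12 is necessarily cis; the trisubstituted C1=C2 alkene is inert.

**Step 8**
Reactants: 10, the lactone triol
Product: 11, (2E)-5-{(7S)-7-[(1R)-1,2-dihydroxyethyl]-7-methyl-2-oxo-2,5,6,7-tetrahydrooxepin-3-yl}-3-(propan-2-yl)pent-2-enal
Conditions: activated MnO2 (15 equiv), CH2Cl2, rt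
Reagents that add atoms: none
Why: MnO2 oxidises only the allylic primary alcohol to the enal, leaving the 1,2-diol and the alkene geometry untouched.

**Step 9**
Reactants: 11, the enal diol
Product: 12, (2E)-5-{(7S)-7-[(1S)-1-hydroxy-2-iodoethyl]-7-methyl-2-oxo-2,5,6,7-tetrahydrooxepin-3-yl}-3-(propan-2-yl)pent-2-enal
Conditions: I2, PPh3, imidazole, THF, 0 °C
Reagents that add atoms: iodine, II
Why: Appel (Garegg–Samuelsson) iodination is selective for the primary over the hindered secondary alcohol; the descriptor at C7 changes to S only because CH2I outranks C8, the geometry is unchanged.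

**Step 10**
Reactants: 12, the iodohydrin enal; 13, methyl propiolate
Product: 14, methyl (4E)-3-hydroxy-7-{(7S)-7-[(1S)-1-hydroxy-2-iodoethyl]-7-methyl-2-oxo-2,5,6,7-tetrahydrooxepin-3-yl}-2-methylidene-5-(propan-2-yl)hept-4-enoate (both C3 epimers)
Conditions: DIBAL-H (3.0 equiv), NMO, THF, 0 °C; 13 (3.3 equiv), 0 °C; then 12, 0 °C → rt
Reagents that add atoms: none
Why: Vinylalumination (aluminium-mediated MBH surrogate): hydroalumination of the propiolate gives an α-(methoxycarbonyl)vinylalane that adds 1,2 to the enal without amine catalysts (which could alkylate at C–I or isomerise the enal); the new carbinol centre is removed in step 12.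

**Step 11**
Reactants: 14, the MBH diol
Product: 15, methyl (4E)-3-acetoxy-7-{(7S)-7-[(1S)-1-acetoxy-2-iodoethyl]-7-methyl-2-oxo-2,5,6,7-tetrahydrooxepin-3-yl}-2-methylidene-5-(propan-2-yl)hept-4-enoate
Conditions: Ac2O, pyridine, DMAP (5 mol%), CH2Cl2, 0 °C; used without storage
Reagents that add atoms: acetic anhydride, CC(=O)OC(C)=O
Why: One acetylation installs the C7 acetate of the target and turns the MBH alcohol into the leaving group for the ring closure.

**Step 12**
Reactants: 15, the iodo MBH diacetate
Product: 16, sarcrassin D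
Conditions: 15 added over 8 h to Ru(bpy)3(PF6)2 (5 mol%), iPr2NEt (10 equiv), degassed MeCN (final 3 mM), blue LEDs, rt; then DBU (1 equiv), 0 °C
Reagents that add atoms: none
Why: Proposed new method: the α-aminoalkyl radical from iPr2NEt abstracts iodine to give the C6 primary radical, which closes the 14-membered ring by endo attack on the acrylate CH2 (C5); Ru(I) reduces the α-ester radical to the enolate, which expels the C3 acetate (E1cB) to give the dienoate with CO2Me trans to C2 (DBU converges any H-trapped β-acetoxy ester); closest known reactions are intermolecular photoredox allylation of alkyl radicals with MBH acetates, halogen-atom-transfer Giese additions and Porter/Pattenden 14-endo radical macrocyclisations onto acrylates; Ru(bpy)3 is chosen for its low triplet energy so the diene is not E/Z-scrambled, and no stereocentre is touched.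

## Compound list

1 | hex-1-en-5-yne | C=CCCC#C | starting material
2 | (2E)-3-methylhepta-2,6-dien-1-ol | OC/C=C(\C)CCC=C | intermediate
3 | [(2R,3R)-3-(but-3-en-1-yl)-3-methyloxiran-2-yl]methanol | OC[C@H]1O[C@]1(C)CCC=C | intermediate
4 | 4-methylpent-2-yn-1-ol | CC(C)C#CCO | starting material
5 | (2Z)-3-iodo-4-methylpent-2-en-1-ol | OC/C=C(\I)C(C)C | intermediate
6 | 2,4-dibromobut-1-ene | C=C(Br)CCBr | starting material
7 | (2E)-6-bromo-3-(propan-2-yl)hepta-2,6-dien-1-ol | OC/C=C(\CCC(Br)=C)C(C)C | intermediate
8 | (5E)-7-hydroxy-2-methylidene-5-(propan-2-yl)hept-5-enoic acid | OC/C=C(\CCC(=C)C(O)=O)C(C)C | intermediate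
9 | (2R,3S)-1,2-dihydroxy-3-methylhept-6-en-3-yl (5E)-7-hydroxy-2-methylidene-5-(propan-2-yl)hept-5-enoate | OC[C@@H](O)[C@](C)(CCC=C)OC(=O)C(=C)CC/C(=C\CO)C(C)C | intermediate
10 | (7S)-7-[(1R)-1,2-dihydroxyethyl]-3-[(3E)-5-hydroxy-3-(propan-2-yl)pent-3-en-1-yl]-7-methyl-6,7-dihydrooxepin-2(5H)-one | OC[C@@H](O)[C@]1(C)CCC=C(CC/C(=C\CO)C(C)C)C(=O)O1 | intermediate
11 | (2E)-5-{(7S)-7-[(1R)-1,2-dihydroxyethyl]-7-methyl-2-oxo-2,5,6,7-tetrahydrooxepin-3-yl}-3-(propan-2-yl)pent-2-enal | OC[C@@H](O)[C@]1(C)CCC=C(CC/C(=C\C=O)C(C)C)C(=O)O1 | intermediate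
12 | (2E)-5-{(7S)-7-[(1S)-1-hydroxy-2-iodoethyl]-7-methyl-2-oxo-2,5,6,7-tetrahydrooxepin-3-yl}-3-(propan-2-yl)pent-2-enal | IC[C@@H](O)[C@]1(C)CCC=C(CC/C(=C\C=O)C(C)C)C(=O)O1 | intermediate
13 | methyl propiolate | C#CC(=O)OC | starting material
14 | methyl (4E)-3-hydroxy-7-{(7S)-7-[(1S)-1-hydroxy-2-iodoethyl]-7-methyl-2-oxo-2,5,6,7-tetrahydrooxepin-3-yl}-2-methylidene-5-(propan-2-yl)hept-4-enoate (C3 epimers) | IC[C@@H](O)[C@]1(C)CCC=C(CC/C(=C\C(O)C(=C)C(=O)OC)C(C)C)C(=O)O1 | intermediate
15 | methyl (4E)-3-acetoxy-7-{(7S)-7-[(1S)-1-acetoxy-2-iodoethyl]-7-methyl-2-oxo-2,5,6,7-tetrahydrooxepin-3-yl}-2-methylidene-5-(propan-2-yl)hept-4-enoate (C3 epimers) | IC[C@@H](OC(C)=O)[C@]1(C)CCC=C(CC/C(=C\C(OC(C)=O)C(=C)C(=O)OC)C(C)C)C(=O)O1 | intermediate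
16 | sarcrassin D, (7R,8S) in cembrane numbering | COC(=O)/C1=C/C=C(/C(C)C)CCC2=CCC[C@](C)(OC2=O)[C@H](OC(C)=O)CC1 | target

## Summary

**Total steps:** 12.
**Longest linear sequence:** 10 (steps 3–12: 4 → 5 → 7 → 8 → 9 → 10 → 11 → 12 → 14 → 15 → 16).

**Three steps most likely to fail, each with a fallback that changes the approach:**

1. **Step 12 (radical macrocyclisation).** The C6 radical can instead undergo a 1,5-H shift from the allylic C10–H, a bridging 6-exo attack on the lactone enoate, or simple reduction. Fallback: make C5–C6 intermolecularly by Giese addition of the radical from acetylated 12 to a large excess of methyl 2-(dimethoxyphosphoryl)acrylate, then close the ring by intramolecular Horner–Wadsworth–Emmons reaction (LiCl/DBU) of that phosphonate with the C3 enal.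

2. **Step 6 (Ti-mediated carboxylate opening at the tertiary carbon).** Ti-promoted elimination to an allylic diol and tertiary-to-secondary acyl migration are the risks. Fallback: form the quaternary C–O(acyl) bond intramolecularly. Ozonise the vinyl group of 3 to the C11 aldehyde, carry out a Z-selective Ando olefination with an α-substituted diaryl phosphonoacetate bearing the east chain, and close the lactone by acid-catalysed 7-exo attack of the Z-acid on the epoxide. No free tertiary ester and no metathesis are involved.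

3. **Step 7 (RCM to a trisubstituted ε-lactone from a hindered 2-substituted acrylate).** Slow closure, dimerisation or Ru–H isomerisation are the risks. Fallback: open 3 with acrylic acid and close the unsubstituted lactone (a much easier RCM), then α-iodinate it and attach the east chain by B-alkyl Suzuki coupling with the 9-BBN adduct of the diene made from 5 and a vinyl metal.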